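**Retrosynthetic overview**
1. The target is (2S)-7,4'-dihydroxyflavan-(4β→6)-(−)-epiafzelechin. Global hydrogenolysis is the last step; before it, the interflavan bond C4(upper)–C6(lower) is made by Friedel–Crafts attack of a C8-brominated lower unit on the (2S)-flavan-4-yl cation.
2. Ring C of the lower unit (O1–C2–C3–C4) is annulated in one operation onto 3,5-bis(benzyloxy)benzyne by a γ-tosyloxy lithium alkoxide: O1 adds to C8a, and the aryl carbanion left at C4a closes onto C4.
3. Enabling feature: in ring A of the lower unit C4a and C8a are adjacent and C5, next to C4a, carries oxygen. The C4a≡C8a aryne therefore takes O1 at C8a and puts the carbanion at C4a between two oxygens. O1 and the C4 leaving group are 1,3-related on a chain whose C2/C3 centres are not touched, so syn becomes 2,3-cis.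
4. Stereocentres: lower C2/C3 from an Evans syn-glycolate aldol; upper C2 from a Pd-catalysed enantioselective conjugate addition to a chromone; upper C4 in the Friedel–Crafts step.
5. Ring order: upper ring C is present from the chromone; lower ring C forms in the key step; all aromatic rings are bought.

Key step: step 4

Assumption: the Pd/t-BuPyOx conjugate addition is taken to show on 7-alkoxychromones the facial sense known for cyclic enones, so the (R)-ligand is chosen for the (2S)-flavanone.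

**Step 1**
Reactants: 1 (4S)-4-benzyl-3-[2-(benzyloxy)acetyl]-1,3-oxazolidin-2-one; 2 4-(benzyloxy)benzaldehyde
Product: 5 (4S)-4-benzyl-3-[(2S,3R)-2-(benzyloxy)-3-[4-(benzyloxy)phenyl]-3-hydroxypropanoyl]-1,3-oxazolidin-2-one, via Z-boron enolate 3 (not isolated), via boron aldolate 4 (not isolated)
Conditions: Bu2BOTf, Et3N, CH2Cl2, −78 → 0 °C; 2, −78 → 0 °C; then MeOH, pH 7 buffer, 30% H2O2, 0 °C
Reagents that add atoms: none
Why: Evans syn-glycolate aldol: the Z-boron enolate reacts through a chair Zimmerman–Traxler transition state on the face not shielded by the benzyl group of the (S)-auxiliary, which should set both new centres as (2S,3R)-syn, the future C3 and C2 of the lower unit.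

**Step 2**
Reactants: 5
Product: 6 (1R,2R)-2-(benzyloxy)-1-[4-(benzyloxy)phenyl]propane-1,3-diol
Conditions: LiBH4, THF, MeOH (1 equiv), 0 °C → rt
Reagents that add atoms: none
Why: Reductive cleavage of the N-acyloxazolidinone by LiBH4 (hydride attack at the exocyclic imide carbonyl) should give the 1,3-diol and release the auxiliary without touching either stereocentre.

**Step 3**
Reactants: 6
Product: 7 (2R,3R)-2-(benzyloxy)-3-[4-(benzyloxy)phenyl]-3-hydroxypropyl 4-methylbenzenesulfonate
Conditions: TsCl (1.05 equiv), pyridine, CH2Cl2, 0 °C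
Reagents that add atoms: tosyl chloride Cc1ccc(S(Cl)(=O)=O)cc1
Why: Selective sulfonylation: the primary hydroxyl should react well ahead of the hindered secondary benzylic one, and under amine base the hydroxy tosylate should not close to an oxetane.

**Step 4**
Reactants: 7; 8 1,3-bis(benzyloxy)-5-bromobenzene
Product: 13 (2R,3R)-3,5,7-tris(benzyloxy)-2-[4-(benzyloxy)phenyl]chromane (tetra-O-benzyl-(−)-epiafzelechin), via lithium alkoxide 9 (not isolated), via ortho-lithiated bromide 10 (not isolated), via 3,5-bis(benzyloxy)benzyne 11 (not isolated), via aryllithium 12 (not isolated)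
Conditions: 7, lithium 2,2,6,6-tetramethylpiperidide (LiTMP, made in the flask from 2,2,6,6-tetramethylpiperidine and n-BuLi; 1.0 equiv), THF, −78 °C; 8 (2.0 equiv); LiTMP (2.2 equiv) dropwise, −78 °C; slowly to 0 °C, then rt; aq NH4Cl
Reagents that add atoms: none
Why: Proposed new method: LiTMP deprotonates the alcohol (9) and the arene ortho to bromine (10); on warming 10 loses LiBr to give aryne 11, the alkoxide oxygen adds to the aryne carbon remote from the flanking benzyloxy group (future C8a), and the resulting 2,6-dialkoxyaryllithium 12 (carbanion at future C4a) displaces the primary tosylate. The closest known reactions are the meta-selective addition of alkoxides and amides to 3-alkoxyarynes generated with lithium amides, aryne annulations in which an O-nucleophile adds and the aryl anion is trapped by a tethered electrophile, and the Parham cyclialkylation of o-lithioaryl 3-halopropyl ethers to chromanes. Ring C of the lower unit closes in two events, intermolecular O1–C8a bond formation followed by a 6-exo-tet SN2 closure of C4–C4a. No new stereocentre is formed: C2 and C3 come unchanged from the syn aldol, and because neither C–O bond at these centres is broken the syn relationship becomes 2,3-cis (2R,3R). The step needs O-attack at C8a, which the inductive effect of the benzyloxy group next to C4a should secure (distorted 3-alkoxyaryne, carbanion stabilised between two oxygens). It also needs cyclisation to outrun proton capture and oxetane closure, which the aprotic amide medium, the low temperature and the lithium counter-ion of the γ-tosyloxy alkoxide should secure.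

**Step 5**
Reactants: 13
Product: 14 (2R,3R)-3,5,7-tris(benzyloxy)-2-[4-(benzyloxy)phenyl]-8-bromochromane
Conditions: NBS (1.0 equiv), CH2Cl2, −78 °C → rt
Reagents that add atoms: N-bromosuccinimide O=C1CCC(=O)N1Br
Why: Electrophilic aromatic bromination: in 5,7-dialkoxyflavans C8 is the more reactive and less hindered free position of ring A (C6 lies between two benzyloxy groups), so monobromination should block C8 and leave C6 as the only nucleophilic site for step 9.

**Step 6**
Reactants: 15 7-hydroxy-4H-chromen-4-one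
Product: 16 7-(benzyloxy)-4H-chromen-4-one
Conditions: BnBr, K2CO3, DMF, rt
Reagents that add atoms: benzyl bromide BrCc1ccccc1
Why: Williamson ether synthesis on the acidic 7-hydroxyl; no stereocentre is involved.

**Step 7**
Reactants: 16; 17 [4-(benzyloxy)phenyl]boronic acid
Product: 18 (2S)-7-(benzyloxy)-2-[4-(benzyloxy)phenyl]chroman-4-one
Conditions: Pd(OCOCF3)2 (5 mol %), (R)-4-tert-butyl-2-(pyridin-2-yl)-4,5-dihydro-1,3-oxazole ((R)-t-BuPyOx, 6 mol %), NH4PF6 (30 mol %), H2O (5 equiv), ClCH2CH2Cl, 60 °C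
Reagents that add atoms: none
Why: Palladium-catalysed enantioselective conjugate addition of an arylboronic acid to a chromone (aryl–palladium insertion, then protonation of the palladium enolate by water); the pyridine-oxazoline ligand controls the face of C2 and should give the (2S)-flavanone.

**Step 8**
Reactants: 18
Product: 19 (2S,4S)-7-(benzyloxy)-2-[4-(benzyloxy)phenyl]chroman-4-ol
Conditions: NaBH4, THF/MeOH, 0 °C
Reagents that add atoms: none
Why: Borohydride reduction of the flavanone; axial hydride attack should give mainly the 2,4-cis alcohol, whose C4 configuration is of no consequence because C4 is ionised in step 9.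

**Step 9**
Reactants: 19; 14
Product: 21 (2R,3R)-3,5,7-tris(benzyloxy)-6-[(2S,4R)-7-(benzyloxy)-2-[4-(benzyloxy)phenyl]chroman-4-yl]-2-[4-(benzyloxy)phenyl]-8-bromochromane, via flavan-4-yl cation 20 (not isolated)
Conditions: 14 (2.5 equiv), TMSOTf (0.2 equiv), 4 Å molecular sieves, CH2Cl2, −78 → −30 °C; Et3N quench
Reagents that add atoms: none
Why: Friedel–Crafts alkylation (SN1): the Lewis acid ionises the benzylic alcohol to cation 20, stabilised by O1 and the 7-benzyloxy group, which is captured by C6, the only free position of ring A of 14; pseudoaxial attack on the half-chair cation anti to the pseudoequatorial C2 aryl group should set C4 as R (2,4-trans).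

**Step 10**
Reactants: 21
Product: 22 (2R,3R)-6-[(2S,4R)-7-hydroxy-2-(4-hydroxyphenyl)chroman-4-yl]-2-(4-hydroxyphenyl)chromane-3,5,7-triol (target, CNP0167324.2)
Conditions: H2 (1 atm), Pd(OH)2/C, NaOAc (2 equiv), THF/MeOH, rt
Reagents that add atoms: none
Why: Catalytic hydrogenolysis of the six benzyl ethers and of the C8–Br bond; NaOAc buffers the HBr and no stereocentre is affected.

**Compound list**
1 | (4S)-4-benzyl-3-[2-(benzyloxy)acetyl]-1,3-oxazolidin-2-one | O=C(COCc1ccccc1)N1[C@@H](Cc2ccccc2)COC1=O | starting material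
2 | 4-(benzyloxy)benzaldehyde | O=Cc1ccc(OCc2ccccc2)cc1 | starting material
3 | Z-dibutylboron enolate of 1 | CCCCB(CCCC)O/C(=C\OCc1ccccc1)N1[C@@H](Cc2ccccc2)COC1=O | intermediate
4 | dibutylboron aldolate of 5 | O=C([C@@H](OCc1ccccc1)[C@@H](c1ccc(OCc2ccccc2)cc1)OB(CCCC)CCCC)N1[C@@H](Cc2ccccc2)COC1=O | intermediate
5 | (4S)-4-benzyl-3-[(2S,3R)-2-(benzyloxy)-3-[4-(benzyloxy)phenyl]-3-hydroxypropanoyl]-1,3-oxazolidin-2-one | O=C([C@@H](OCc1ccccc1)[C@@H](c1ccc(OCc2ccccc2)cc1)O)N1[C@@H](Cc2ccccc2)COC1=O | intermediate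
6 | (1R,2R)-2-(benzyloxy)-1-[4-(benzyloxy)phenyl]propane-1,3-diol | OC[C@@H](OCc1ccccc1)[C@@H](c1ccc(OCc2ccccc2)cc1)O | intermediate
7 | (2R,3R)-2-(benzyloxy)-3-[4-(benzyloxy)phenyl]-3-hydroxypropyl 4-methylbenzenesulfonate | Cc1ccc(S(=O)(=O)OC[C@@H](OCc2ccccc2)[C@@H](c2ccc(OCc3ccccc3)cc2)O)cc1 | intermediate
8 | 1,3-bis(benzyloxy)-5-bromobenzene | Brc1cc(OCc2ccccc2)cc(OCc2ccccc2)c1 | starting material
9 | lithium alkoxide of 7 | Cc1ccc(S(=O)(=O)OC[C@@H](OCc2ccccc2)[C@@H](c2ccc(OCc3ccccc3)cc2)O[Li])cc1 | intermediate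
10 | [2,4-bis(benzyloxy)-6-bromophenyl]lithium | [Li]c1c(Br)cc(OCc2ccccc2)cc1OCc1ccccc1 | intermediate
11 | 3,5-bis(benzyloxy)benzyne | C1#CC(OCc2ccccc2)=CC(OCc2ccccc2)=C1 | intermediate
12 | aryllithium from O-addition of 9 to 11 (lithium at future C4a) | Cc1ccc(S(=O)(=O)OC[C@@H](OCc2ccccc2)[C@@H](c2ccc(OCc3ccccc3)cc2)Oc2cc(OCc3ccccc3)cc(OCc3ccccc3)c2[Li])cc1 | intermediate
13 | (2R,3R)-3,5,7-tris(benzyloxy)-2-[4-(benzyloxy)phenyl]chromane | c1(OCc2ccccc2)cc3c(c(OCc4ccccc4)c1)C[C@@H](OCc1ccccc1)[C@@H](c1ccc(OCc2ccccc2)cc1)O3 | intermediate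
14 | (2R,3R)-3,5,7-tris(benzyloxy)-2-[4-(benzyloxy)phenyl]-8-bromochromane | c1(OCc2ccccc2)c(Br)c3c(c(OCc4ccccc4)c1)C[C@@H](OCc1ccccc1)[C@@H](c1ccc(OCc2ccccc2)cc1)O3 | intermediate
15 | 7-hydroxy-4H-chromen-4-one | O=c1ccoc2cc(O)ccc12 | starting material
16 | 7-(benzyloxy)-4H-chromen-4-one | O=c1ccoc2cc(OCc3ccccc3)ccc12 | intermediate
17 | [4-(benzyloxy)phenyl]boronic acid | OB(O)c1ccc(OCc2ccccc2)cc1 | starting material
18 | (2S)-7-(benzyloxy)-2-[4-(benzyloxy)phenyl]chroman-4-one | O=C1C[C@@H](c2ccc(OCc3ccccc3)cc2)Oc2cc(OCc3ccccc3)ccc12 | intermediate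
19 | (2S,4S)-7-(benzyloxy)-2-[4-(benzyloxy)phenyl]chroman-4-ol | O[C@H]1C[C@@H](c2ccc(OCc3ccccc3)cc2)Oc2cc(OCc3ccccc3)ccc12 | intermediate
20 | (2S)-7-(benzyloxy)-2-[4-(benzyloxy)phenyl]chroman-4-ylium | [CH+]1C[C@@H](c2ccc(OCc3ccccc3)cc2)Oc2cc(OCc3ccccc3)ccc12 | intermediate
21 | (2R,3R)-3,5,7-tris(benzyloxy)-6-[(2S,4R)-7-(benzyloxy)-2-[4-(benzyloxy)phenyl]chroman-4-yl]-2-[4-(benzyloxy)phenyl]-8-bromochromane | C(c1ccccc1)Oc1ccc([C@@H]2C[C@@H](c3c(OCc5ccccc5)c(Br)c4c(c3OCc3ccccc3)C[C@@H](OCc3ccccc3)[C@@H](c3ccc(OCc5ccccc5)cc3)O4)c3ccc(OCc4ccccc4)cc3O2)cc1 | intermediate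
22 | (2R,3R)-6-[(2S,4R)-7-hydroxy-2-(4-hydroxyphenyl)chroman-4-yl]-2-(4-hydroxyphenyl)chromane-3,5,7-triol | Oc1ccc([C@@H]2C[C@@H](c3c(O)cc4c(c3O)C[C@@H](O)[C@@H](c3ccc(O)cc3)O4)c3ccc(O)cc3O2)cc1 | target

**Step count and risks**
Total step count: 10. Longest linear sequence: 7 steps (steps 1, 2, 3, 4, 5, 9, 10).

Steps most likely to fail:

1. Step 4 (key step). The aryllithium may capture a proton before it cyclises, the lithium alkoxide may add too slowly so that the aryne self-condenses, or the tosylate may be lost by oxetane closure or elimination. The fallback forms the same two bonds one after the other by known reactions; it sets out from 5 and 8 and comes back at 13. Silylation of 5 (TBSOTf, 2,6-lutidine) gives silyl ether F1. LiBH4 reduction gives primary alcohol F2. Tf2O with 2,6-lutidine at −78 °C gives triflate F3. F3 is added to the ortho-lithiated bromide 10, made from 8 and LiTMP and kept at −78 °C so that LiBr is not lost; SN2 alkylation forms C4–C4a and gives aryl bromide F4. TBAF removes the silyl group to give bromo alcohol F5. Palladium-catalysed intramolecular C–O coupling (Buchwald–Hartwig etherification; Pd(OAc)2, 2-(di-tert-butylphosphino)-1,1'-binaphthyl, Cs2CO3, toluene, 70 °C) then closes O1–C8a with retention at C2 and gives 13.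

2. Step 9. Facial selectivity at C4 may be poor, and attack by the hindered, bromine-deactivated C6 may be slow enough for the cation to self-condense or eliminate. The fallback makes the interflavan bond first on a symmetrical, unhindered nucleophile and builds the lower ring C afterwards; it sets out from 19 and comes back at 22. Friedel–Crafts reaction of 19 with excess phloroglucinol (BF3·OEt2, dioxane) gives the 2,4-trans triol F6, separable from its cis isomer at this stage. Triflation of the unhindered para-hydroxyl (PhNTf2, K2CO3) gives monotriflate F7, and benzylation (BnBr, K2CO3) gives bis(benzyl ether) F8. Under the conditions of step 4, LiTMP converts F8 by ortho-deprotonation and loss of lithium triflate into aryne F9, which takes up alkoxide 9 to give aryllithium F10 and then, by cyclialkylation, the bromine-free protected dimer F11. Because the aryl ring of F8 is locally symmetrical, either ortho position leads to the same 4→6 connectivity. Hydrogenolysis as in step 10 converts F11 into 22.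

3. Step 7. Enantioselectivity may be insufficient or of the opposite sense, and addition to the electron-rich chromone may be slow. The fallback replaces catalytic C–C bond formation by a kinetic resolution; it sets out from 2 and commercial 1-[4-(benzyloxy)-2-hydroxyphenyl]ethan-1-one and comes back at 19. Claisen–Schmidt condensation (KOH, EtOH) gives chalcone F12. Oxa-Michael cyclisation (NaOAc, EtOH, reflux) gives racemic flavanone F13. Noyori asymmetric transfer hydrogenation under kinetic-resolution conditions (RuCl(p-cymene)[(S,S)-TsDPEN], HCO2H/Et3N) should reduce the (2S)-enantiomer selectively to 19 and leave the (2R)-enantiomer of F13 unreduced.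

**Further compounds**
F1 | step 4 | (4S)-4-benzyl-3-[(2S,3R)-2-(benzyloxy)-3-[4-(benzyloxy)phenyl]-3-[(tert-butyldimethylsilyl)oxy]propanoyl]-1,3-oxazolidin-2-one | O=C([C@@H](OCc1ccccc1)[C@@H](c1ccc(OCc2ccccc2)cc1)O[Si](C)(C)C(C)(C)C)N1[C@@H](Cc2ccccc2)COC1=O
F2 | step 4 | (2R,3R)-2-(benzyloxy)-3-[4-(benzyloxy)phenyl]-3-[(tert-butyldimethylsilyl)oxy]propan-1-ol | OC[C@@H](OCc1ccccc1)[C@@H](c1ccc(OCc2ccccc2)cc1)O[Si](C)(C)C(C)(C)C
F3 | step 4 | (2R,3R)-2-(benzyloxy)-3-[4-(benzyloxy)phenyl]-3-[(tert-butyldimethylsilyl)oxy]propyl trifluoromethanesulfonate | FC(F)(F)S(=O)(=O)OC[C@@H](OCc1ccccc1)[C@@H](c1ccc(OCc2ccccc2)cc1)O[Si](C)(C)C(C)(C)C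
F4 | step 4 | [(1R,2R)-2-(benzyloxy)-1-[4-(benzyloxy)phenyl]-3-[2-bromo-4,6-bis(benzyloxy)phenyl]propoxy](tert-butyl)dimethylsilane | Brc1cc(OCc2ccccc2)cc(OCc2ccccc2)c1C[C@@H](OCc1ccccc1)[C@@H](c1ccc(OCc2ccccc2)cc1)O[Si](C)(C)C(C)(C)C
F5 | step 4 | (1R,2R)-2-(benzyloxy)-1-[4-(benzyloxy)phenyl]-3-[2-bromo-4,6-bis(benzyloxy)phenyl]propan-1-ol | Brc1cc(OCc2ccccc2)cc(OCc2ccccc2)c1C[C@@H](OCc1ccccc1)[C@@H](c1ccc(OCc2ccccc2)cc1)O
F6 | step 9 | 2-[(2S,4R)-7-(benzyloxy)-2-[4-(benzyloxy)phenyl]chroman-4-yl]benzene-1,3,5-triol | C(c1ccccc1)Oc1ccc([C@@H]2C[C@@H](c3c(O)cc(O)cc3O)c3ccc(OCc4ccccc4)cc3O2)cc1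
F7 | step 9 | 4-[(2S,4R)-7-(benzyloxy)-2-[4-(benzyloxy)phenyl]chroman-4-yl]-3,5-dihydroxyphenyl trifluoromethanesulfonate | C(c1ccccc1)Oc1ccc([C@@H]2C[C@@H](c3c(O)cc(OS(=O)(=O)C(F)(F)F)cc3O)c3ccc(OCc4ccccc4)cc3O2)cc1
F8 | step 9 | 3,5-bis(benzyloxy)-4-[(2S,4R)-7-(benzyloxy)-2-[4-(benzyloxy)phenyl]chroman-4-yl]phenyl trifluoromethanesulfonate | C(c1ccccc1)Oc1ccc([C@@H]2C[C@@H](c3c(OCc4ccccc4)cc(OS(=O)(=O)C(F)(F)F)cc3OCc3ccccc3)c3ccc(OCc4ccccc4)cc3O2)cc1
F9 | step 9 | 3,5-bis(benzyloxy)-4-[(2S,4R)-7-(benzyloxy)-2-[4-(benzyloxy)phenyl]chroman-4-yl]benzyne | C(c1ccccc1)Oc1ccc([C@@H]2C[C@@H](C=3C(OCc4ccccc4)=CC#CC3OCc3ccccc3)c3ccc(OCc4ccccc4)cc3O2)cc1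
F10 | step 9 | aryllithium from O-addition of 9 to F9 (lithium at future C4a) | C(c1ccccc1)Oc1ccc([C@@H]2C[C@@H](c3c(OCc5ccccc5)cc(O[C@H](c5ccc(OCc6ccccc6)cc5)[C@H](OCc5ccccc5)COS(=O)(=O)c5ccc(C)cc5)c([Li])c3OCc3ccccc3)c3ccc(OCc4ccccc4)cc3O2)cc1
F11 | step 9 | (2R,3R)-3,5,7-tris(benzyloxy)-6-[(2S,4R)-7-(benzyloxy)-2-[4-(benzyloxy)phenyl]chroman-4-yl]-2-[4-(benzyloxy)phenyl]chromane | C(c1ccccc1)Oc1ccc([C@@H]2C[C@@H](c3c(OCc5ccccc5)cc4c(c3OCc3ccccc3)C[C@@H](OCc3ccccc3)[C@@H](c3ccc(OCc5ccccc5)cc3)O4)c3ccc(OCc4ccccc4)cc3O2)cc1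
F12 | step 7 | (E)-1-[4-(benzyloxy)-2-hydroxyphenyl]-3-[4-(benzyloxy)phenyl]prop-2-en-1-one | O=C(/C=C/c1ccc(OCc2ccccc2)cc1)c1ccc(OCc2ccccc2)cc1O
F13 | step 7 | rac-7-(benzyloxy)-2-[4-(benzyloxy)phenyl]chroman-4-one | O=C1CC(c2ccc(OCc3ccccc3)cc2)Oc2cc(OCc3ccccc3)ccc12
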